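The constants of this flask are hidden, so you work from two runs.

all flasks: gas 11 mM (held)

| charge | electrophile | free base | remark | time |
|---|---|---|---|---|
| Sunday's | 0.20 M | 0.60 M | the very flask that is asked about, followed so far |  |
| Monday's | 0.40 M | 0.60 M | run made earlier |  |
| flask | 0.20 M | 0.600 M |  | 10 h |

- Sunday's (time / min: electrophile / %, product / %): 25.0: 96, 1; 50.0: 85, 8; 80.0: 77, 13; 120: 71, 17
- Monday's (time / h: electrophile / %, product / %): 0.500: 93, 2; 1.33: 85, 8; 3.00: 71, 13; 8.00: 27, 40

(standard deviation of a reading: 1.5 percentage points)

- percentages count the electrophile that a species holds: one idle adduct counts as two
- product is meant together with its idle adduct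
- at the start none of nucleophile is dissolved
- steps thought possible: electrophile + nucleophile -> acid set free + product; nucleophile + acid set free <-> protonated nucleophile; acid set free + free base <-> salt of the base; electrophile + product <-> idle adduct; gas <-> nucleophile; acid set free -> by-product carried off
- what has gone from electrophile into another species counts as reacted, even if it can come back
- the earlier runs do not show how much of nucleophile is bound; that part of a forecast is a guess
- in an amount of product, one idle adduct counts as one product

1. part of the electrophile that has reacted at 10 h
2. share of the unused nucleophile that is free and not bound as protonated nucleophile, at 10 h

Sunday's last reading gives 0.0170 M/h of product. Monday's last reading, with twice the electrophile, gives 0.0200 M/h. Call this the molar pace: product made per hour since the start, as a concentration. The two spans differ in length as well as in charge, so this is only a reading: up to those times the pace looks zero-order in electrophile.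

Carry Sunday's pace forward. For 10 h that estimates 0.170 M of product in this flask, which would leave 0.0300 M of its charge. At the late end, take that rest as held in idle adduct, so free product is the amount made minus the rest. Monday's last reading gives a rough binding constant, 43.7 /M. Free electrophile is then the rest divided by one plus that constant times free product, or 0.00422 M. Your reckoning is 97.9 % reacted. The readings give you no free share.

The forecast differs. It takes a rate in proportion to electrophile, with “no clear slowing as salt builds up”, and says 75 % reacted and, as a guess, 50 % free.

The flask gives 93.5 % reacted and 5.44 % free.

    electrophile + nucleophile → acid set free + product (k = 1.70 /M/min)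
    nucleophile + acid set free ⇌ protonated nucleophile, settled at all times (K = 41000 /M)
    acid set free + free base ⇌ salt of the base (K = 37000 /M, k = 0.170 /M/min)
    electrophile + product ⇌ idle adduct, settled at all times (K = 36.0 /M)
    gas ⇌ nucleophile, rate k5*(csat - [nucleophile]) (kL = 0.0530 /min)
    acid set free → by-product carried off (k = 0.00160 /min)

In this flask the pace gives 0.0850 M of product at 5.00 h, and 0.0831 M stands there. At 10 h the flask holds 0.142 M against your 0.170 M. For the neighbour charged with 0.80 M of electrophile, the same pace gives 0.170 M of product by 10 h. That neighbour makes 0.241 M, reaches 57.9 % reacted, and keeps 42.1 % of its electrophile unbound.

All runs come from a simulation for substances that don't exist, and the scatter is random.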